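**Plan**
- The enabling feature is ring A (C3a, C4, C5, C6, C7, C7a): a resorcinol fused to the five-membered ring through C3a–C7a, with oxygen at C4 (ortho to C3a) and C6 (para to C3a). This maps onto a 2-alkyl-3-benzyloxyfuran whose ring oxygen becomes the C6 hydroxyl.
- Retrosynthetic cuts, in order: the exocyclic C1–C(=O)Ar bond (carbonylative coupling at an enol triflate); C3a–C7a and C6–C7 (furan/ynone Diels–Alder and bridge opening); the ynone C–C bond (Weinreb amide); the C2–aryl bond (α-arylation); the C3–furan bond (conjugate Friedel–Crafts); the enone C=C (aldol condensation).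
- Forward: the chain is joined first (steps 1–6), the five-membered ring and ring A arise together in step 7, then the aroyl group is attached and the C1=C2 alkene is hydrogenated.
- Stereochemistry: C3 comes from the Sc(OTf)3–pybox-catalysed Friedel–Crafts addition (step 3). C1 and C2 come from syn addition of H2 anti to the C3 aryl group (step 12), which gives the all-cis (1R,2R,3R) indane encoded in the target SMILES.

Key step: step 7

Assumption: the pybox enantiomer meant in step 3 is whichever gives the R centre; the sense of induction is not assigned in advance.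

**Step 1**
Reactants: 1 3-bromofuran
Product: 2 3-(benzyloxy)furan
Conditions: BnOH (2 equiv), CuI (10 mol %), 3,4,7,8-tetramethyl-1,10-phenanthroline (20 mol %), Cs2CO3, PhMe, 110 °C, sealed tube
Reagents that add atoms: benzyl alcohol, OCc1ccccc1
Why: Copper-catalysed Ullmann-type C–O coupling of a heteroaryl bromide with a primary alcohol, which is the standard way to etherify a position that does not undergo nucleophilic aromatic substitution.

**Step 2**
Reactants: 3 4-(benzyloxy)benzaldehyde; 4 2-acetyl-1-methylimidazole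
Product: 5 (E)-3-[4-(benzyloxy)phenyl]-1-(1-methyl-1H-imidazol-2-yl)prop-2-en-1-one
Conditions: KOH (20 mol %), EtOH, 0 → 23 °C
Reagents that add atoms: none
Why: Claisen–Schmidt condensation of a methyl ketone with a non-enolisable aryl aldehyde, in which elimination from the aldol gives the conjugated E-alkene.

**Step 3**
Reactants: 2 3-(benzyloxy)furan (1.5 equiv); 5 (E)-3-[4-(benzyloxy)phenyl]-1-(1-methyl-1H-imidazol-2-yl)prop-2-en-1-one
Product: 6 (3R)-3-[3-(benzyloxy)furan-2-yl]-3-[4-(benzyloxy)phenyl]-1-(1-methyl-1H-imidazol-2-yl)propan-1-one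
Conditions: Sc(OTf)3 (10 mol %), 2,6-bis(cis-8,8a-dihydro-3aH-indeno[1,2-d]oxazol-2-yl)pyridine (12 mol %, enantiomer giving the R centre), 4 Å MS, MeCN, −40 °C
Reagents that add atoms: none
Why: Catalytic enantioselective Friedel–Crafts (Michael-type) alkylation, in which the acyl imidazole binds the scandium–pybox complex as an N,O-chelate so that one face of the enone is shielded and the furan attacks the β-carbon through C2, its most nucleophilic position, setting the R centre that becomes C3 of the target.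

**Step 4**
Reactants: 6 (3R)-3-[3-(benzyloxy)furan-2-yl]-3-[4-(benzyloxy)phenyl]-1-(1-methyl-1H-imidazol-2-yl)propan-1-one; 7 1-bromo-3,5-bis(benzyloxy)benzene
Product: 8 (3R)-3-[3-(benzyloxy)furan-2-yl]-3-[4-(benzyloxy)phenyl]-2-[3,5-bis(benzyloxy)phenyl]-1-(1-methyl-1H-imidazol-2-yl)propan-1-one (both C2 epimers)
Conditions: Pd(OAc)2 (5 mol %), Xantphos (6 mol %), NaOt-Bu (2.2 equiv), PhMe, 80 °C
Reagents that add atoms: none
Why: Buchwald–Hartwig α-arylation of a ketone enolate at its only enolisable position, with a wide-bite-angle bisphosphine to keep the palladium from being held by the N,O-chelating substrate and to favour reductive elimination; the new C2 centre is erased later and the non-acidic C3–H is untouched.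

**Step 5**
Reactants: 8 (3R)-3-[3-(benzyloxy)furan-2-yl]-3-[4-(benzyloxy)phenyl]-2-[3,5-bis(benzyloxy)phenyl]-1-(1-methyl-1H-imidazol-2-yl)propan-1-one
Product: 10 (3R)-3-[3-(benzyloxy)furan-2-yl]-3-[4-(benzyloxy)phenyl]-2-[3,5-bis(benzyloxy)phenyl]-N-methoxy-N-methylpropanamide, via acylimidazolium triflate 9 (not isolated)
Conditions: MeOTf (1.2 equiv), 4 Å MS, MeCN, 23 °C; then MeNH(OMe) (3 equiv), 23 °C
Reagents that add atoms: N,O-dimethylhydroxylamine, CNOC
Why: N-methylation turns the acyl imidazole into an acyl imidazolium, an activated acyl donor from which the amine displaces 1,3-dimethylimidazol-2-ylidene (acyl transfer), the established unmasking of 2-acyl imidazoles.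

**Step 6**
Reactants: 10 (3R)-3-[3-(benzyloxy)furan-2-yl]-3-[4-(benzyloxy)phenyl]-2-[3,5-bis(benzyloxy)phenyl]-N-methoxy-N-methylpropanamide; 11 ethynylmagnesium bromide (3 equiv)
Product: 12 (5R)-5-[3-(benzyloxy)furan-2-yl]-5-[4-(benzyloxy)phenyl]-4-[3,5-bis(benzyloxy)phenyl]pent-1-yn-3-one (both C4 epimers)
Conditions: THF, 0 → 23 °C; inverse quench into cold 0.5 M aq. HCl
Reagents that add atoms: none
Why: Weinreb ketone synthesis, in which the chelated tetrahedral intermediate prevents a second addition and the acidic inverse quench protonates the released amine before it can add to the terminal ynone.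

**Step 7**
Reactants: 12 (5R)-5-[3-(benzyloxy)furan-2-yl]-5-[4-(benzyloxy)phenyl]-4-[3,5-bis(benzyloxy)phenyl]pent-1-yn-3-one
Product: 14 (3R)-4-(benzyloxy)-3-[4-(benzyloxy)phenyl]-2-[3,5-bis(benzyloxy)phenyl]-6-hydroxy-2,3-dihydro-1H-inden-1-one, via oxanorbornadiene cycloadduct 13 (not isolated)
Conditions: PhMe (0.01 M), BHT (cat.), 100 °C; then camphorsulfonic acid (10 mol %), 23 °C
Reagents that add atoms: none
Why: Heating brings the electron-rich 3-benzyloxyfuran (diene termini furan C2 and C5) and the electron-poor terminal ynone into a concerted, asynchronous intramolecular furan Diels–Alder reaction that gives oxanorbornadiene 13. The five-membered ring closes in the 5-exo sense through the C3a–C7a bond between the tethered termini, and the six-membered ring closes as the [4+2] ring itself through C3a–C7a and C6–C7. The acid then ionises the bridge at the tertiary, doubly allylic C3a–O bond and the cyclohexadienyl cation loses the C6 proton, so the furan oxygen stays on C6 as the phenol, the benzyloxy group ends on C4 and C1 is a ketone; this is the known furan–alkynone cycloaddition/aromatisation route to phenols. No lasting stereocentre is made (both bridgeheads become sp2, C2 stays epimerisable) and C3 is a spectator. The selectivities needed are the regiochemistry of the cycloaddition, fixed by the three-atom tether, and the direction of bridge opening: only C3a–O cleavage can end in an arene because C3a carries no hydrogen, whereas the benzyloxy-assisted ionisation at C6–O is expected to be reversible and unproductive, which is why a catalytic sulfonic acid with a non-nucleophilic counter-ion in dry toluene is used.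

**Step 8**
Reactants: 14 (3R)-4-(benzyloxy)-3-[4-(benzyloxy)phenyl]-2-[3,5-bis(benzyloxy)phenyl]-6-hydroxy-2,3-dihydro-1H-inden-1-one
Product: 15 (3R)-4,6-bis(benzyloxy)-3-[4-(benzyloxy)phenyl]-2-[3,5-bis(benzyloxy)phenyl]-2,3-dihydro-1H-inden-1-one
Conditions: BnBr (1.1 equiv), K2CO3 (1.5 equiv), acetone, 23 °C
Reagents that add atoms: benzyl bromide, BrCc1ccccc1
Why: Williamson etherification, in which the carbonate deprotonates the phenol far more readily than the ketone α-position, so O-alkylation should outrun C-alkylation at C2.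

**Step 9**
Reactants: 15 (3R)-4,6-bis(benzyloxy)-3-[4-(benzyloxy)phenyl]-2-[3,5-bis(benzyloxy)phenyl]-2,3-dihydro-1H-inden-1-one
Product: 16 (1R)-5,7-bis(benzyloxy)-1-[4-(benzyloxy)phenyl]-2-[3,5-bis(benzyloxy)phenyl]-1H-inden-3-yl trifluoromethanesulfonate
Conditions: Tf2O (1.3 equiv), 2,6-di-tert-butyl-4-methylpyridine (1.5 equiv), CH2Cl2, 0 → 23 °C
Reagents that add atoms: trifluoromethanesulfonic anhydride, O=S(=O)(OS(=O)(=O)C(F)(F)F)C(F)(F)F
Why: Enol triflate formation by O-triflation of the ketone and loss of its only α-hydrogen, run with a hindered, weak pyridine base instead of an amide base so that the newly acidified, doubly benzylic indene C1–H (the former C3–H) is not removed and the stereocentre is kept.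

**Step 10**
Reactants: 17 1-(benzyloxy)-4-bromobenzene
Product: 19 [4-(benzyloxy)phenyl]tributylstannane, via aryllithium 18 (not isolated)
Conditions: n-BuLi (1.05 equiv), THF, −78 °C; then Bu3SnCl, −78 → 23 °C
Reagents that add atoms: tributyltin chloride, CCCC[Sn](Cl)(CCCC)CCCC
Why: Bromine–lithium exchange followed by trapping of the aryllithium with a tin electrophile, a routine preparation of aryl stannanes that the benzyl ether tolerates at low temperature.

**Step 11**
Reactants: 16 (1R)-5,7-bis(benzyloxy)-1-[4-(benzyloxy)phenyl]-2-[3,5-bis(benzyloxy)phenyl]-1H-inden-3-yl trifluoromethanesulfonate; 19 [4-(benzyloxy)phenyl]tributylstannane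
Product: 20 {(1S)-5,7-bis(benzyloxy)-1-[4-(benzyloxy)phenyl]-2-[3,5-bis(benzyloxy)phenyl]-1H-inden-3-yl}[4-(benzyloxy)phenyl]methanone
Conditions: Pd(PPh3)4 (10 mol %), LiCl (3 equiv), CO (1 atm), 1,4-dioxane, 80 °C; neutral work-up without fluoride or amine
Reagents that add atoms: carbon monoxide, [C-]#[O+]
Why: Carbonylative Stille coupling, in which zerovalent palladium inserts into the C–OTf bond, CO insertion gives the acyl palladium faster than the slow aryl transfer from tin, and the base-free medium leaves the C1–H centre intact (the descriptor changes from R to S only because the substituent priorities change).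

**Step 12**
Reactants: 20 {(1S)-5,7-bis(benzyloxy)-1-[4-(benzyloxy)phenyl]-2-[3,5-bis(benzyloxy)phenyl]-1H-inden-3-yl}[4-(benzyloxy)phenyl]methanone
Product: 21 [(1R,2R,3R)-2-(3,5-dihydroxyphenyl)-4,6-dihydroxy-3-(4-hydroxyphenyl)-2,3-dihydro-1H-inden-1-yl](4-hydroxyphenyl)methanone
Conditions: H2 (1 atm), 10% Pd/C, EtOAc–MeOH (1:1), 23 °C
Reagents that add atoms: none
Why: Heterogeneous catalytic hydrogenation delivers H2 syn to the tetrasubstituted alkene from the face opposite the aryl group on the neighbouring sp3 carbon, which sets C1 and C2 cis to each other and to the C3 aryl group, while the five benzyl ethers are removed by hydrogenolysis under the same neutral conditions that should not epimerise the ketone α-centre.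

**Compound list**
1 | 3-bromofuran | Brc1ccoc1 | starting material
2 | 3-(benzyloxy)furan | c1occc1OCc1ccccc1 | intermediate
3 | 4-(benzyloxy)benzaldehyde | O=Cc1ccc(OCc2ccccc2)cc1 | starting material
4 | 2-acetyl-1-methylimidazole | CC(=O)c1nccn1C | starting material
5 | (E)-3-[4-(benzyloxy)phenyl]-1-(1-methyl-1H-imidazol-2-yl)prop-2-en-1-one | O=C(/C=C/c1ccc(OCc2ccccc2)cc1)c1nccn1C | intermediate
6 | (3R)-3-[3-(benzyloxy)furan-2-yl]-3-[4-(benzyloxy)phenyl]-1-(1-methyl-1H-imidazol-2-yl)propan-1-one | O=C(C[C@H](c1ccc(OCc2ccccc2)cc1)c1occc1OCc1ccccc1)c1nccn1C | intermediate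
7 | 1-bromo-3,5-bis(benzyloxy)benzene | Brc1cc(OCc2ccccc2)cc(OCc2ccccc2)c1 | starting material
8 | (3R)-3-[3-(benzyloxy)furan-2-yl]-3-[4-(benzyloxy)phenyl]-2-[3,5-bis(benzyloxy)phenyl]-1-(1-methyl-1H-imidazol-2-yl)propan-1-one (both C2 epimers) | O=C(C(c1cc(OCc2ccccc2)cc(OCc2ccccc2)c1)[C@H](c1ccc(OCc2ccccc2)cc1)c1occc1OCc1ccccc1)c1nccn1C | intermediate
9 | 2-{(3R)-3-[3-(benzyloxy)furan-2-yl]-3-[4-(benzyloxy)phenyl]-2-[3,5-bis(benzyloxy)phenyl]propanoyl}-1,3-dimethylimidazolium trifluoromethanesulfonate | C[n+]1ccn(C)c1C(=O)C(c1cc(OCc2ccccc2)cc(OCc2ccccc2)c1)[C@H](c1ccc(OCc2ccccc2)cc1)c1occc1OCc1ccccc1.[O-]S(=O)(=O)C(F)(F)F | intermediate (not isolated)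
10 | (3R)-3-[3-(benzyloxy)furan-2-yl]-3-[4-(benzyloxy)phenyl]-2-[3,5-bis(benzyloxy)phenyl]-N-methoxy-N-methylpropanamide (both C2 epimers) | CON(C)C(=O)C(c1cc(OCc2ccccc2)cc(OCc2ccccc2)c1)[C@H](c1ccc(OCc2ccccc2)cc1)c1occc1OCc1ccccc1 | intermediate
11 | ethynylmagnesium bromide | C#C[Mg]Br | starting material
12 | (5R)-5-[3-(benzyloxy)furan-2-yl]-5-[4-(benzyloxy)phenyl]-4-[3,5-bis(benzyloxy)phenyl]pent-1-yn-3-one (both C4 epimers) | C#CC(=O)C(c1cc(OCc2ccccc2)cc(OCc2ccccc2)c1)[C@H](c1ccc(OCc2ccccc2)cc1)c1occc1OCc1ccccc1 | intermediate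
13 | (3R)-4-(benzyloxy)-3-[4-(benzyloxy)phenyl]-2-[3,5-bis(benzyloxy)phenyl]-2,3-dihydro-3a,6-epoxyinden-1(6H)-one (bridge on either face, C2 epimers) | O=C1C(c2cc(OCc3ccccc3)cc(OCc3ccccc3)c2)[C@H](c2ccc(OCc3ccccc3)cc2)C23OC(C=C2OCc2ccccc2)C=C13 | intermediate (not isolated)
14 | (3R)-4-(benzyloxy)-3-[4-(benzyloxy)phenyl]-2-[3,5-bis(benzyloxy)phenyl]-6-hydroxy-2,3-dihydro-1H-inden-1-one (C2 epimerisable) | O=C1c2cc(O)cc(OCc3ccccc3)c2[C@@H](c2ccc(OCc3ccccc3)cc2)C1c1cc(OCc3ccccc3)cc(OCc3ccccc3)c1 | intermediate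
15 | (3R)-4,6-bis(benzyloxy)-3-[4-(benzyloxy)phenyl]-2-[3,5-bis(benzyloxy)phenyl]-2,3-dihydro-1H-inden-1-one (C2 epimerisable) | O=C1c2cc(OCc3ccccc3)cc(OCc3ccccc3)c2[C@@H](c2ccc(OCc3ccccc3)cc2)C1c1cc(OCc3ccccc3)cc(OCc3ccccc3)c1 | intermediate
16 | (1R)-5,7-bis(benzyloxy)-1-[4-(benzyloxy)phenyl]-2-[3,5-bis(benzyloxy)phenyl]-1H-inden-3-yl trifluoromethanesulfonate | O=S(=O)(OC1=C(c2cc(OCc3ccccc3)cc(OCc3ccccc3)c2)[C@H](c2ccc(OCc3ccccc3)cc2)c2c(OCc3ccccc3)cc(OCc3ccccc3)cc12)C(F)(F)F | intermediate
17 | 1-(benzyloxy)-4-bromobenzene | Brc1ccc(OCc2ccccc2)cc1 | starting material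
18 | [4-(benzyloxy)phenyl]lithium | [Li]c1ccc(OCc2ccccc2)cc1 | intermediate (not isolated)
19 | [4-(benzyloxy)phenyl]tributylstannane | CCCC[Sn](CCCC)(CCCC)c1ccc(OCc2ccccc2)cc1 | intermediate
20 | {(1S)-5,7-bis(benzyloxy)-1-[4-(benzyloxy)phenyl]-2-[3,5-bis(benzyloxy)phenyl]-1H-inden-3-yl}[4-(benzyloxy)phenyl]methanone | O=C(c1ccc(OCc2ccccc2)cc1)C1=C(c2cc(OCc3ccccc3)cc(OCc3ccccc3)c2)[C@H](c2ccc(OCc3ccccc3)cc2)c2c(OCc3ccccc3)cc(OCc3ccccc3)cc12 | intermediate
21 | [(1R,2R,3R)-2-(3,5-dihydroxyphenyl)-4,6-dihydroxy-3-(4-hydroxyphenyl)-2,3-dihydro-1H-inden-1-yl](4-hydroxyphenyl)methanone (all-cis) | O=C(c1ccc(O)cc1)[C@H]1c2cc(O)cc(O)c2[C@@H](c2ccc(O)cc2)[C@H]1c1cc(O)cc(O)c1 | target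

**Totals**
Total step count: 12.
Longest linear sequence: 10 steps (steps 2 to 9, then 11 and 12, starting from 3 and 4).

**Steps most likely to fail**

Step 7. The oxygen bridge may open at the wrong bond: ionisation at C6–O, which the C4 benzyloxy group assists, could be followed by loss of the benzyl group or a skeletal shift instead of return to the cycloadduct, so that aromatisation to the C6 phenol is outrun. The fallback sets out from Weinreb amide 10 and comes back at phenol 14; it keeps the same two ring-forming bonds but makes the bridge opening regiospecific through an enolate.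
- Vinylmagnesium bromide in THF should give (5R)-5-[3-(benzyloxy)furan-2-yl]-5-[4-(benzyloxy)phenyl]-4-[3,5-bis(benzyloxy)phenyl]pent-1-en-3-one F1.
- Heating in toluene should close C3a–C7a and C6–C7 to the oxanorbornene (3R)-4-(benzyloxy)-3-[4-(benzyloxy)phenyl]-2-[3,5-bis(benzyloxy)phenyl]-2,3,7,7a-tetrahydro-3a,6-epoxyinden-1(6H)-one F2.
- LiN(SiMe3)2 at −78 °C, with an acetic acid quench at that temperature, removes the C7a proton; the enolate expels the bridge oxygen from C3a by E1cB, the only C–O bond β to it, to give (3R)-4-(benzyloxy)-3-[4-(benzyloxy)phenyl]-2-[3,5-bis(benzyloxy)phenyl]-6-hydroxy-2,3,6,7-tetrahydro-1H-inden-1-one F3.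
- Dess–Martin periodinane buffered with NaHCO3 oxidises the C6 carbinol to (3R)-4-(benzyloxy)-3-[4-(benzyloxy)phenyl]-2-[3,5-bis(benzyloxy)phenyl]-2,3-dihydro-1H-indene-1,6(7H)-dione F4, which enolises in the flask to 14.

Step 3. Enantioselectivity may be eroded by an uncatalysed background addition of the very nucleophilic furan, a second alkylation may occur at furan C5, or the alkoxyfuran may decompose on the Lewis acid. The fallback sets out from furan 2 and comes back at ketone 6; it forms the C3–aryl bond instead of the C3–furan bond in the asymmetric step.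
- n-BuLi in THF at −78 °C should give 3-(benzyloxy)-2-lithiofuran F5, which is formylated with DMF to 3-(benzyloxy)furan-2-carbaldehyde F6.
- A Horner–Wadsworth–Emmons reaction with diethyl [2-(methoxy(methyl)amino)-2-oxoethyl]phosphonate (LiCl, DBU, MeCN) gives (E)-3-[3-(benzyloxy)furan-2-yl]-N-methoxy-N-methylprop-2-enamide F7.
- Hayashi–Miyaura addition of [4-(benzyloxy)phenyl]boronic acid with Rh(acac)(C2H4)2 and the BINAP enantiomer that gives the R centre (dioxane–water, 100 °C) gives (3R)-3-[3-(benzyloxy)furan-2-yl]-3-[4-(benzyloxy)phenyl]-N-methoxy-N-methylpropanamide F8.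
- 2-Lithio-1-methylimidazole F9, made from 1-methylimidazole and n-BuLi at −78 °C, adds to the Weinreb amide to give 6.

Step 11. The hindered tetrasubstituted triflate may couple directly without CO insertion or stall at oxidative addition, and the doubly benzylic C1–H may be deprotonated during long heating or tin removal, which would erode the configuration. The fallback sets out from triflate 16 and comes back at ketone 20; it forms the same C–C bond at the alcohol oxidation level without tin or heat.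
- Nozaki–Hiyama–Kishi coupling with aldehyde 3 (CrCl2, NiCl2 cat., DMF, 23 °C) should give {(1S)-5,7-bis(benzyloxy)-1-[4-(benzyloxy)phenyl]-2-[3,5-bis(benzyloxy)phenyl]-1H-inden-3-yl}[4-(benzyloxy)phenyl]methanol F10 as a mixture of carbinol epimers.
- MnO2 in CH2Cl2 oxidises the allylic, benzylic alcohol to 20 under neutral conditions.

**Further compounds**
F1 | step 7 | (5R)-5-[3-(benzyloxy)furan-2-yl]-5-[4-(benzyloxy)phenyl]-4-[3,5-bis(benzyloxy)phenyl]pent-1-en-3-one | C=CC(=O)C(c1cc(OCc2ccccc2)cc(OCc2ccccc2)c1)[C@H](c1ccc(OCc2ccccc2)cc1)c1occc1OCc1ccccc1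
F2 | step 7 | (3R)-4-(benzyloxy)-3-[4-(benzyloxy)phenyl]-2-[3,5-bis(benzyloxy)phenyl]-2,3,7,7a-tetrahydro-3a,6-epoxyinden-1(6H)-one | O=C1C(c2cc(OCc3ccccc3)cc(OCc3ccccc3)c2)[C@H](c2ccc(OCc3ccccc3)cc2)C23OC(C=C2OCc2ccccc2)CC13
F3 | step 7 | (3R)-4-(benzyloxy)-3-[4-(benzyloxy)phenyl]-2-[3,5-bis(benzyloxy)phenyl]-6-hydroxy-2,3,6,7-tetrahydro-1H-inden-1-one | O=C1C(c2cc(OCc3ccccc3)cc(OCc3ccccc3)c2)[C@H](c2ccc(OCc3ccccc3)cc2)C2=C1CC(O)C=C2OCc1ccccc1
F4 | step 7 | (3R)-4-(benzyloxy)-3-[4-(benzyloxy)phenyl]-2-[3,5-bis(benzyloxy)phenyl]-2,3-dihydro-1H-indene-1,6(7H)-dione | O=C1C(c2cc(OCc3ccccc3)cc(OCc3ccccc3)c2)[C@H](c2ccc(OCc3ccccc3)cc2)C2=C1CC(=O)C=C2OCc1ccccc1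
F5 | step 3 | 3-(benzyloxy)-2-lithiofuran | [Li]c1occc1OCc1ccccc1
F6 | step 3 | 3-(benzyloxy)furan-2-carbaldehyde | O=Cc1occc1OCc1ccccc1
F7 | step 3 | (E)-3-[3-(benzyloxy)furan-2-yl]-N-methoxy-N-methylprop-2-enamide | CON(C)C(=O)/C=C/c1occc1OCc1ccccc1
F8 | step 3 | (3R)-3-[3-(benzyloxy)furan-2-yl]-3-[4-(benzyloxy)phenyl]-N-methoxy-N-methylpropanamide | CON(C)C(=O)C[C@H](c1ccc(OCc2ccccc2)cc1)c1occc1OCc1ccccc1
F9 | step 3 | 2-lithio-1-methylimidazole | [Li]c1nccn1C
F10 | step 11 | {(1S)-5,7-bis(benzyloxy)-1-[4-(benzyloxy)phenyl]-2-[3,5-bis(benzyloxy)phenyl]-1H-inden-3-yl}[4-(benzyloxy)phenyl]methanol | OC(c1ccc(OCc2ccccc2)cc1)C1=C(c2cc(OCc3ccccc3)cc(OCc3ccccc3)c2)[C@H](c2ccc(OCc3ccccc3)cc2)c2c(OCc3ccccc3)cc(OCc3ccccc3)cc12
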